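The ratio of product in Friday's flask to product in Tuesday's stood at 1.27 at the first reading and at 1.07 at the last, and I began from that drift, since the two flasks differed in their reagent charge, 170 mM against 110 mM, and not in their starting material.

| flask | starting material | reagent | time |
|---|---|---|---|
| Tuesday's | 100 mM | 110 mM |  |
| Friday's | 100 mM | 170 mM |  |
| Monday's | 200 mM | 110 mM |  |
| Thursday's | 50.0 mM | 220 mM | 23 min |

- Tuesday's run (time / min: [product] / mM): 2.9: 10.0; 5.8: 19.5; 8.6: 24.8; 12: 29.0; 14: 30.2; 17: 31.6; 20: 31.5; 23: 32.3
- Friday's run (time / min: [product] / mM): 2.9: 12.7; 5.8: 21.9; 8.6: 28.4; 12: 31.0; 14: 32.0; 17: 32.5; 20: 34.4; 23: 34.7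
- Monday's run (time / min: [product] / mM): 2.9: 18.2; 5.8: 33.4; 8.6: 40.6; 12: 45.1; 14: 47.1; 17: 48.8; 20: 50.0; 23: 50.7

(readings scatter by 0.5 mM)

- Overall: starting material + reagent -> product.
- Constant volume, constant temperature.
- "The second partner" is reagent.
- An order is taken over about fifteen percent of the charge, up and down.

- the power of [starting material] that the first rate follows, about the charge of the Tuesday's run; measure it at two percent of starting material made into product (one fixed amount of product, the same in the runs compared)
- the power of [reagent] that the first rate follows, about the charge of the Tuesday's run; measure it at two percent of starting material made into product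
- product in the Thursday's run at 23 min, as a share of the starting material charged

The gap behind the ratio stayed about the same: Friday led by 2.70 mM at 2.9 min and by 2.40 mM at 23 min. So the extra reagent won its lead in the first minutes, and from 14 min on Friday gained 2.70 mM against Tuesday's 2.10 mM, which did not close the gap; the ratio fell because a gap of like size came to stand on larger totals, Tuesday's having grown from 10.0 mM to 32.3 mM.

To carry this over I defined a stall time, the last reading of product divided by the mean rate up to the first reading, that is, the time that first pace takes to make that product. As readings, it came to 9.37 min for Tuesday, 7.92 min for Friday and 8.08 min for Monday. Friday's was shorter than Tuesday's, so more reagent raised the first rate and shortened the stall.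

From the first readings I took powers of 0.864 in c(starting material) and 0.549 in c(reagent), both coarse, being read over whole steps of the charge. They put Thursday's first rate at 2.77 mM min⁻¹. Thursday's reagent charge of 220 mM stood above Friday's 170 mM and Tuesday's 110 mM, so I used Friday's stall time and reached 22.0 mM, or 43.9 % of the charge.

The forecast gave powers of 0.75 and 0.3 and, by “saturation scaling”, 42 %, so it differed from my reckoning in all of these.

The flask gave powers of 0.65 and 0.46, and 38.7 % of Thursday's starting material as product at 23 min.

    starting material ⇌ intermediate + by-product (0.08640 min⁻¹, 6.540 L mol⁻¹ min⁻¹)
    intermediate + reagent → product (6.240 L mol⁻¹ min⁻¹)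
    starting material → decomposed substrate (0.1104 min⁻¹)
    2 starting material → homo dimer (0.3408 L mol⁻¹ min⁻¹)

Where two percent of Tuesday's charge had turned, Friday's rate was 4.3 mM min⁻¹ against Tuesday's 3.5 mM min⁻¹, and that simulated rate gives Friday a stall time of 8.13 min. Thursday's product of 19.3 mM, divided by my first rate, gives a stall time of 6.98 min, shorter than Friday's 7.92 min.

The readings come from a simulation for substances that don't exist, noise included.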